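**Retrosynthetic overview**
- Ring C (the pyranone) is the only ring made, and it is made last: the O1–C8a aryl–oxygen bond is cut to give an open-chain 2-methoxy-1,3-diketone, closed in the forward direction by a dehydrogenative C–H/O–H cyclisation.
- The diketone is cut between the CH(OMe) carbon and the benzoyl carbon: C-benzoylation of an α-methoxy aryl ketone with benzoyl chloride, which brings in ring B.
- The α-methoxy ketone comes from Friedel–Crafts acylation of 1,2,3,4-tetramethoxybenzene (ring A with all four methoxy groups) with methoxyacetyl chloride, which carries the future 3-OMe.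

Assumption: the target has no stereocentre or stereogenic axis, so it is one achiral compound and no stereocontrol is needed; 1,2,3,4-tetramethoxybenzene is taken as a catalogue starting material.

**Step 1**
Reactants: 1 1,2,3,4-tetramethoxybenzene; 2 methoxyacetyl chloride
Product: 3 2-methoxy-1-(2,3,4,5-tetramethoxyphenyl)ethan-1-one
Conditions: SnCl4 (1.1 equiv), CH2Cl2, −10 to 0 °C; then 1 M HCl
Reagents that add atoms: methoxyacetyl chloride (2), COCC(=O)Cl
Why: Friedel–Crafts acylation of a strongly activated arene whose two free positions are equivalent, so only one regioisomer can form, with the mild Lewis acid at low temperature chosen to avoid ortho-demethylation and decarbonylation of the acylium ion.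

**Step 2**
Reactants: 3 2-methoxy-1-(2,3,4,5-tetramethoxyphenyl)ethan-1-one; 4 benzoyl chloride
Product: 6 2-methoxy-1-phenyl-3-(2,3,4,5-tetramethoxyphenyl)propane-1,3-dione, via lithium enolate 5 (not isolated)
Conditions: LiN(SiMe3)2 (2.1 equiv), PhMe–THF, −78 °C; then PhCOCl (1.0 equiv), −78 to 0 °C; 1 M HCl quench
Reagents that add atoms: benzoyl chloride (4), O=C(Cl)c1ccccc1; lithium bis(trimethylsilyl)amide, [Li]N([Si](C)(C)C)[Si](C)(C)C (lithium into 5 only)
Why: Claisen-type C-acylation of the chelated (Z)-lithium enolate by the acid chloride, with the second equivalent of base holding the product as its lithium diketonate until the quench so that it is not acylated again; the CH(OMe) centre of 6 is racemic and enolisable and disappears in step 3.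

**Step 3**
Reactants: 6 2-methoxy-1-phenyl-3-(2,3,4,5-tetramethoxyphenyl)propane-1,3-dione
Product: 7 3,5,6,7,8-pentamethoxy-2-phenyl-4H-chromen-4-one (3,5,6,7,8-pentamethoxyflavone)
Conditions: Pd(OAc)2 (10 mol %), 3-nitropyridine (10 mol %), t-BuOOBz (2.0 equiv), C6F6–DMI (3:2), 90 °C
Reagents that add atoms: none
Why: Proposed new method: the enol oxygen of 6 binds divalent palladium, the single C–H of ring A (ortho to the aroyl carbonyl and activated by its ortho and para methoxy groups) is cleaved by carboxylate-assisted electrophilic palladation to a seven-membered oxapalladacycle, the perester oxidises this to tetravalent palladium, and C(aryl)–O reductive elimination closes ring C (C–C elimination would need a four-membered ring), so the site is fixed by C–H metalation and no methoxy group can be displaced; the closest known reaction type is palladium-catalysed phenol- or carboxylic-acid-directed C–H activation/C–O cyclisation to dibenzofurans and benzocoumarins, not yet shown with a 1,3-diketone enol as the oxygen partner.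

**Compound list**
1 | 1,2,3,4-tetramethoxybenzene | COc1ccc(OC)c(OC)c1OC | starting material
2 | methoxyacetyl chloride | COCC(=O)Cl | starting material
3 | 2-methoxy-1-(2,3,4,5-tetramethoxyphenyl)ethan-1-one | COCC(=O)c1cc(OC)c(OC)c(OC)c1OC | intermediate
4 | benzoyl chloride | O=C(Cl)c1ccccc1 | starting material
5 | lithium (Z)-2-methoxy-1-(2,3,4,5-tetramethoxyphenyl)ethen-1-olate (formed in the flask, not isolated) | [Li]O/C(=C\OC)c1cc(OC)c(OC)c(OC)c1OC | intermediate
6 | 2-methoxy-1-phenyl-3-(2,3,4,5-tetramethoxyphenyl)propane-1,3-dione (racemic, keto/enol mixture) | COC(C(=O)c1ccccc1)C(=O)c1cc(OC)c(OC)c(OC)c1OC | intermediate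
7 | 3,5,6,7,8-pentamethoxy-2-phenyl-4H-chromen-4-one (3,5,6,7,8-pentamethoxyflavone, achiral) | COc1c(OC)c(OC)c2c(=O)c(OC)c(-c3ccccc3)oc2c1OC | target

**Total step count:** 3. **Longest linear sequence:** 3 steps (1 → 3 → 6 → 7).

**Steps most likely to fail, with fallbacks**

Step 3 (the proposed new cyclisation) is the most likely to fail. The catalyst may be tied up as a palladium bis(diketonate). Palladation may occur on ring B and close the ring onto the wrong aryl group. Benzoate may be transferred instead of the enol oxygen. One-electron oxidants are deliberately avoided, because radical cations of polymethoxyarenes are attacked at methoxy-bearing carbons and the 5-OMe would be lost. The fallback uses known chemistry, sets out from 3 and comes back to the route at 7. Ring bromination of 3 at its only aromatic C–H (N-bromosuccinimide, MeCN, room temperature) gives 1-(2-bromo-3,4,5,6-tetramethoxyphenyl)-2-methoxyethan-1-one F1. Deprotonation with LiN(SiMe3)2 (2.1 equiv, −78 °C) gives lithium (Z)-1-(2-bromo-3,4,5,6-tetramethoxyphenyl)-2-methoxyethen-1-olate F2, which is C-benzoylated with 4 as in step 2 to give 1-(2-bromo-3,4,5,6-tetramethoxyphenyl)-2-methoxy-3-phenylpropane-1,3-dione F3. Intramolecular copper-catalysed Ullmann O-arylation of the diketone enolate (CuI 10 mol %, 1,10-phenanthroline, K2CO3, DMF, 100 °C) then displaces bromide and closes ring C to give 7.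

Step 2 is the second risk: O-acylation to an enol benzoate, double acylation, or retro-Claisen cleavage on work-up. The fallback sets out from 3 and comes back at 6, replacing acylation by aldol addition and oxidation. Enolate 5 is made with LiN(i-Pr)2 (THF, −78 °C) and added to benzaldehyde, then quenched with dilute HCl, to give 3-hydroxy-2-methoxy-3-phenyl-1-(2,3,4,5-tetramethoxyphenyl)propan-1-one F4 as a diastereomer mixture, which does not matter. Dess–Martin periodinane (CH2Cl2, NaHCO3, room temperature) oxidises the secondary alcohol to give 6.

Step 1 is the third risk: Lewis-acid demethylation of the methoxy group ortho to the new carbonyl, or loss of CO from the methoxyacetyl cation leading to methoxymethylation. The fallback sets out from 1 and comes back at 3, replacing electrophilic substitution by an aryl anion. Methoxy-directed ortho-lithiation (n-BuLi, TMEDA, THF, 0 °C) gives (2,3,4,5-tetramethoxyphenyl)lithium F5. This adds at −78 °C to the Weinreb amide N,2-dimethoxy-N-methylacetamide (COCC(=O)N(C)OC) to give the chelated tetrahedral adduct lithium 2-methoxy-1-[methoxy(methyl)amino]-1-(2,3,4,5-tetramethoxyphenyl)ethan-1-olate F6, which collapses on quenching with 1 M HCl to give 3.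

**Further compounds**
F1 | step 3 | 1-(2-bromo-3,4,5,6-tetramethoxyphenyl)-2-methoxyethan-1-one | COCC(=O)c1c(Br)c(OC)c(OC)c(OC)c1OC
F2 | step 3 | lithium (Z)-1-(2-bromo-3,4,5,6-tetramethoxyphenyl)-2-methoxyethen-1-olate | [Li]O/C(=C\OC)c1c(Br)c(OC)c(OC)c(OC)c1OC
F3 | step 3 | 1-(2-bromo-3,4,5,6-tetramethoxyphenyl)-2-methoxy-3-phenylpropane-1,3-dione (racemic) | COC(C(=O)c1ccccc1)C(=O)c1c(Br)c(OC)c(OC)c(OC)c1OC
F4 | step 2 | 3-hydroxy-2-methoxy-3-phenyl-1-(2,3,4,5-tetramethoxyphenyl)propan-1-one (racemic, syn/anti mixture) | COC(C(O)c1ccccc1)C(=O)c1cc(OC)c(OC)c(OC)c1OC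
F5 | step 1 | (2,3,4,5-tetramethoxyphenyl)lithium | [Li]c1cc(OC)c(OC)c(OC)c1OC
F6 | step 1 | lithium 2-methoxy-1-[methoxy(methyl)amino]-1-(2,3,4,5-tetramethoxyphenyl)ethan-1-olate (racemic) | COCC(O[Li])(N(C)OC)c1cc(OC)c(OC)c(OC)c1OC
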